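**Retrosynthetic overview** (ring atoms numbered as in the name of 21: C1/C11 oxirane carbons, C2 ester carbon, C5 quaternary carbon, C8 bears CH2OH)
1. 21 ⇒ bis-silyl ether 20; the 11-membered ring is closed last at C2–C3 by a catalytic asymmetric alkenylzinc addition of an alkyne-derived alkenylmetal to an α,β-epoxy aldehyde, with acylation in the same flask.
2. The oxirane (C1, C11) is made before the carbocycle by organocatalytic epoxidation of an α-branched enal.
3. The side-chain carbinol comes from Shi epoxidation of the prenyl group and epoxide-to-allylic-alcohol isomerisation.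
4. C7=C8 comes from a Horner–Wadsworth–Emmons union of aldehyde 3 with phosphonate 9 (three steps from 5-bromo-2-methylpent-2-ene).
5. The quaternary C5 (first stereocentre) comes from a new organocatalytic conjugate alkynylation of geranial. Ring order: oxirane (step 10), then the carbocycle (step 11).

Assumption: geranial is used as the pure E isomer of commercial citral; the sense of induction in steps 1, 10 and 11 is predicted from models and has not been tested on these substrates.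

**Step 1**
Reactants: 1 geranial, (2E)-3,7-dimethylocta-2,6-dienal; 2 potassium ethynyltrifluoroborate
Product: 3 (3R)-3-ethynyl-3,7-dimethyloct-6-enal
Conditions: (S)-2-tert-butyl-3-methylimidazolidin-4-one·CF3CO2H (20 mol %), HF (48 % aq., 1.0 equiv), DME, −20 → 4 °C
Reagents that add atoms: none
Why: Proposed new method: the imidazolidinone turns geranial into an E iminium ion (the activation proven for β,β-disubstituted enals in organocatalytic transfer hydrogenation, where E and Z iminium ions equilibrate and the E form reacts), and the slim sp-hybridised alkynyltrifluoroborate attacks the hindered β-carbon by Friedel–Crafts-type ipso substitution (β-boron-stabilised vinyl cation, loss of BF3, trapped by HF as KBF4) on the Re face left open by the tert-butyl group, giving the (R) quaternary centre; the closest known reaction is the iminium-catalysed conjugate addition of alkenyl- and aryltrifluoroborates to β-monosubstituted enals.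

**Step 2**
Reactants: 4 5-bromo-2-methylpent-2-ene; 5 triethyl phosphonoacetate
Product: 6 ethyl 2-(diethoxyphosphoryl)-6-methylhept-5-enoate (racemic)
Conditions: NaH, NaI (10 mol %), DMF, 0 → 60 °C
Reagents that add atoms: none
Why: SN2 alkylation of the sodium phosphonoacetate carbanion by the primary homoallylic bromide; the new centre is racemic and is destroyed in step 5.

**Step 3**
Reactants: 6 ethyl 2-(diethoxyphosphoryl)-6-methylhept-5-enoate
Product: 8 ethyl (5E)-2-(diethoxyphosphoryl)-6-methyl-7-oxohept-5-enoate, via allylic alcohol 7 (not isolated)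
Conditions: SeO2 (0.3 equiv), t-BuOOH, salicylic acid (cat.), CH2Cl2, rt; then MnO2, CH2Cl2, rt
Reagents that add atoms: tert-butyl hydroperoxide, CC(C)(C)OO
Why: Sharpless–Umbreit allylic oxidation (ene reaction, then [2,3]-sigmatropic shift) is selective for the E-methyl group of the trisubstituted alkene, and MnO2 converges alcohol 7 to the E-enal.

**Step 4**
Reactants: 8 ethyl (5E)-2-(diethoxyphosphoryl)-6-methyl-7-oxohept-5-enoate
Product: 9 ethyl (5E)-2-(diethoxyphosphoryl)-7,7-dimethoxy-6-methylhept-5-enoate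
Conditions: HC(OMe)3, MeOH, pyridinium p-toluenesulfonate (cat.), rt
Reagents that add atoms: trimethyl orthoformate, COC(OC)OC; methanol, CO
Why: Acid-catalysed acetalisation masks the enal for the olefination and reduction ahead and makes the neighbouring alkene electron-poor toward dioxirane.

**Step 5**
Reactants: 3 (3R)-3-ethynyl-3,7-dimethyloct-6-enal; 9 ethyl (5E)-2-(diethoxyphosphoryl)-7,7-dimethoxy-6-methylhept-5-enoate
Product: 10 ethyl (2E,5R)-2-[(3E)-5,5-dimethoxy-4-methylpent-3-en-1-yl]-5-ethynyl-5,9-dimethyldeca-2,8-dienoate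
Conditions: 9, MeMgBr, THF, 0 °C; then 3, 0 → 40 °C
Reagents that add atoms: none
Why: Horner–Wadsworth–Emmons olefination of the unhindered aldehyde with the magnesium phosphonoenolate gives the E trisubstituted enoate (ester trans to the aldehyde-derived CH2, thermodynamic control), which is the C7=C8 geometry of the target.

**Step 6**
Reactants: 10 (as above)
Product: 11 ethyl (2E,5R)-2-[(3E)-5,5-dimethoxy-4-methylpent-3-en-1-yl]-7-[(2R)-3,3-dimethyloxiran-2-yl]-5-ethynyl-5-methylhept-2-enoate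
Conditions: D-fructose-derived Shi ketone (1,2:4,5-di-O-isopropylidene-D-erythro-2,3-hexodiulo-2,6-pyranose, 30 mol %), KHSO5 (as 2KHSO5·KHSO4·K2SO4), K2CO3, Bu4NHSO4 (cat.), MeCN/CH2(OMe)2/aq. Na2B4O7 buffer, 0 °C
Reagents that add atoms: potassium peroxymonosulfate, [K+].[O-]S(=O)(=O)OO
Why: Shi epoxidation: the chiral dioxirane reacts only with the electron-rich prenyl alkene (enoate, ene-acetal and alkyne are deactivated), and the spiro transition state of the D-fructose-derived ketone gives the (R)-epoxide.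

**Step 7**
Reactants: 11 (as above)
Product: 12 (2E,5R)-2-[(3E)-5,5-dimethoxy-4-methylpent-3-en-1-yl]-7-[(2R)-3,3-dimethyloxiran-2-yl]-5-ethynyl-5-methylhept-2-en-1-ol
Conditions: iBu2AlH (3 equiv), CH2Cl2, −78 °C; aq. KNaC4H4O6 work-up
Reagents that add atoms: none
Why: 1,2-Reduction of the enoate by iBu2AlH at −78 °C leaves the epoxide, acetal and alkyne untouched.

**Step 8**
Reactants: 12 (as above)
Product: 14 (2E,6E,9R,12R)-9-ethynyl-12-hydroxy-6-(hydroxymethyl)-2,9,13-trimethyltetradeca-2,6,13-trienal, via diol acetal 13 (not isolated)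
Conditions: Et2Al(TMP) (from Et2AlCl and lithium 2,2,6,6-tetramethylpiperidide, 5 equiv), toluene, 0 °C; then 1 M HCl, THF, rt
Reagents that add atoms: water, O
Why: Yamamoto epoxide-to-allylic-alcohol isomerisation: the aluminium amide binds the oxirane oxygen and removes a methyl proton syn to it (syn β-elimination), so the C–O bond and the (R) configuration at the secondary carbon are kept, and the acidic work-up hydrolyses the dimethyl acetal to the enal.

**Step 9**
Reactants: 14 (as above)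
Product: 15 (2E,6E,9R,12R)-12-[(tert-butyldimethylsilyl)oxy]-6-{[(tert-butyldimethylsilyl)oxy]methyl}-9-ethynyl-2,9,13-trimethyltetradeca-2,6,13-trienal
Conditions: TBSCl (2.5 equiv), imidazole, DMF, rt
Reagents that add atoms: tert-butyldimethylsilyl chloride, CC(C)(C)[Si](C)(C)Cl
Why: Standard imidazole-promoted silylation protects both hydroxyls so that they do not consume borane or zinc reagent or get acylated in step 11.

**Step 10**
Reactants: 15 (as above)
Product: 16 (2S,3R)-3-[(3E,6R,9R)-9-[(tert-butyldimethylsilyl)oxy]-3-{[(tert-butyldimethylsilyl)oxy]methyl}-6-ethynyl-6,10-dimethylundeca-3,10-dien-1-yl]-2-methyloxirane-2-carbaldehyde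
Conditions: 9-amino(9-deoxy)epiquinidine (10 mol %), (S)-TRIP (3,3'-bis(2,4,6-triisopropylphenyl)-1,1'-binaphthyl-2,2'-diyl hydrogen phosphate, 20 mol %), 50 % aq. H2O2, THF, 50 °C
Reagents that add atoms: hydrogen peroxide, OO
Why: Amine-catalysed Weitz–Scheffer-type epoxidation of an α-branched enal: the primary amine forms an iminium ion, hydroperoxide adds to the β-carbon and the enamine closes the oxirane, so only the enal alkene reacts and the trans geometry is kept; the chiral amine/phosphate ion pair is intended to set (2S,3R), and the pseudoenantiomeric 9-amino(9-deoxy)epiquinine/(R)-TRIP pair is taken if calibration on (E)-2-methylpent-2-enal shows the opposite sense.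

**Step 11**
Reactants: 16 (as above); 17 3-methylbut-2-enoyl chloride
Product: 20 [(1S,2S,3E,5R,7E,11R)-5-{(3R)-3-[(tert-butyldimethylsilyl)oxy]-4-methylpent-4-en-1-yl}-8-{[(tert-butyldimethylsilyl)oxy]methyl}-1,5-dimethyl-12-oxabicyclo[9.1.0]dodeca-3,7-dien-2-yl] 3-methylbut-2-enoate, via alkenylborane 18 (not isolated), via zinc alkoxide 19 (not isolated)
Conditions: Cy2BH (from BH3·SMe2 and cyclohexene, 1.1 equiv), toluene, 0 °C; slow addition to Et2Zn (3 equiv), (2S)-(−)-3-exo-(dimethylamino)isoborneol (10 mol %), toluene (0.003 M), 0 °C; then pyridine, 17, 0 °C → rt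
Reagents that add atoms: none
Why: Anti-Markovnikov syn-hydroboration gives the E-alkenylborane, and boron-to-zinc exchange followed by amino-alcohol-catalysed alkenylzinc addition (Oppolzer-type macrocyclisation) closes the 11-membered ring with an E alkene; the (−)-amino alcohol directs attack to the Si face of the aldehyde, which is also the chelation-preferred threo mode for an α,β-epoxy aldehyde, giving (2S), and the zinc alkoxide is esterified in the flask.

**Step 12**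
Reactants: 20 (as above)
Product: 21 [(1S,2S,3E,5R,7E,11R)-5-[(3R)-3-hydroxy-4-methylpent-4-en-1-yl]-8-(hydroxymethyl)-1,5-dimethyl-12-oxabicyclo[9.1.0]dodeca-3,7-dien-2-yl] 3-methylbut-2-enoate (CNP0309478.1)
Conditions: Bu4NF, AcOH, THF, 0 °C → rt
Reagents that add atoms: none
Why: Fluoride-induced desilylation buffered with AcOH removes both TBS ethers without touching the ester or the epoxide.

**Compound list**
1 | geranial, (2E)-3,7-dimethylocta-2,6-dienal | CC(C)=CCC/C(C)=C/C=O | starting material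
2 | potassium ethynyltrifluoroborate | [K+].C#C[B-](F)(F)F | starting material
3 | (3R)-3-ethynyl-3,7-dimethyloct-6-enal | CC(C)=CCC[C@@](CC=O)(C)C#C | intermediate
4 | 5-bromo-2-methylpent-2-ene | CC(C)=CCCBr | starting material
5 | triethyl phosphonoacetate | CCOC(=O)CP(=O)(OCC)OCC | starting material
6 | ethyl 2-(diethoxyphosphoryl)-6-methylhept-5-enoate (racemic) | CCOC(=O)C(CCC=C(C)C)P(=O)(OCC)OCC | intermediate
7 | ethyl (5E)-2-(diethoxyphosphoryl)-7-hydroxy-6-methylhept-5-enoate | CCOC(=O)C(CC/C=C(\C)CO)P(=O)(OCC)OCC | intermediate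
8 | ethyl (5E)-2-(diethoxyphosphoryl)-6-methyl-7-oxohept-5-enoate | CCOC(=O)C(CC/C=C(\C)C=O)P(=O)(OCC)OCC | intermediate
9 | ethyl (5E)-2-(diethoxyphosphoryl)-7,7-dimethoxy-6-methylhept-5-enoate | CCOC(=O)C(CC/C=C(\C)C(OC)OC)P(=O)(OCC)OCC | intermediate
10 | ethyl (2E,5R)-2-[(3E)-5,5-dimethoxy-4-methylpent-3-en-1-yl]-5-ethynyl-5,9-dimethyldeca-2,8-dienoate | CC(C)=CCC[C@@](C/C=C(\CC/C=C(\C)C(OC)OC)C(=O)OCC)(C)C#C | intermediate
11 | ethyl (2E,5R)-2-[(3E)-5,5-dimethoxy-4-methylpent-3-en-1-yl]-7-[(2R)-3,3-dimethyloxiran-2-yl]-5-ethynyl-5-methylhept-2-enoate | CC1(C)O[C@@H]1CC[C@@](C/C=C(\CC/C=C(\C)C(OC)OC)C(=O)OCC)(C)C#C | intermediate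
12 | (2E,5R)-2-[(3E)-5,5-dimethoxy-4-methylpent-3-en-1-yl]-7-[(2R)-3,3-dimethyloxiran-2-yl]-5-ethynyl-5-methylhept-2-en-1-ol | CC1(C)O[C@@H]1CC[C@@](C/C=C(\CC/C=C(\C)C(OC)OC)CO)(C)C#C | intermediate
13 | (2E,5R,8R)-2-[(3E)-5,5-dimethoxy-4-methylpent-3-en-1-yl]-5-ethynyl-5,9-dimethyldeca-2,9-diene-1,8-diol | C=C(C)[C@H](O)CC[C@@](C/C=C(\CC/C=C(\C)C(OC)OC)CO)(C)C#C | intermediate
14 | (2E,6E,9R,12R)-9-ethynyl-12-hydroxy-6-(hydroxymethyl)-2,9,13-trimethyltetradeca-2,6,13-trienal | C=C(C)[C@H](O)CC[C@@](C/C=C(\CC/C=C(\C)C=O)CO)(C)C#C | intermediate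
15 | (2E,6E,9R,12R)-12-[(tert-butyldimethylsilyl)oxy]-6-{[(tert-butyldimethylsilyl)oxy]methyl}-9-ethynyl-2,9,13-trimethyltetradeca-2,6,13-trienal | C=C(C)[C@H](O[Si](C)(C)C(C)(C)C)CC[C@@](C/C=C(\CC/C=C(\C)C=O)CO[Si](C)(C)C(C)(C)C)(C)C#C | intermediate
16 | (2S,3R)-3-[(3E,6R,9R)-9-[(tert-butyldimethylsilyl)oxy]-3-{[(tert-butyldimethylsilyl)oxy]methyl}-6-ethynyl-6,10-dimethylundeca-3,10-dien-1-yl]-2-methyloxirane-2-carbaldehyde | C=C(C)[C@H](O[Si](C)(C)C(C)(C)C)CC[C@@](C/C=C(\CC[C@H]1O[C@]1(C)C=O)CO[Si](C)(C)C(C)(C)C)(C)C#C | intermediate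
17 | 3-methylbut-2-enoyl chloride | CC(C)=CC(=O)Cl | starting material
18 | (2S,3R)-3-[(3E,6R,9R)-9-[(tert-butyldimethylsilyl)oxy]-3-{[(tert-butyldimethylsilyl)oxy]methyl}-6-[(E)-2-(dicyclohexylboranyl)ethenyl]-6,10-dimethylundeca-3,10-dien-1-yl]-2-methyloxirane-2-carbaldehyde | C=C(C)[C@H](O[Si](C)(C)C(C)(C)C)CC[C@@](C/C=C(\CC[C@H]1O[C@]1(C)C=O)CO[Si](C)(C)C(C)(C)C)(C)/C=C/B(C1CCCCC1)C1CCCCC1 | intermediate
19 | ethylzinc (1S,2S,3E,5R,7E,11R)-5-{(3R)-3-[(tert-butyldimethylsilyl)oxy]-4-methylpent-4-en-1-yl}-8-{[(tert-butyldimethylsilyl)oxy]methyl}-1,5-dimethyl-12-oxabicyclo[9.1.0]dodeca-3,7-dien-2-olate | C=C(C)[C@H](O[Si](C)(C)C(C)(C)C)CC[C@@]1(C)/C=C/[C@H](O[Zn]CC)[C@@]2(C)O[C@@H]2CC/C(CO[Si](C)(C)C(C)(C)C)=C\C1 | intermediate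
20 | [(1S,2S,3E,5R,7E,11R)-5-{(3R)-3-[(tert-butyldimethylsilyl)oxy]-4-methylpent-4-en-1-yl}-8-{[(tert-butyldimethylsilyl)oxy]methyl}-1,5-dimethyl-12-oxabicyclo[9.1.0]dodeca-3,7-dien-2-yl] 3-methylbut-2-enoate | C=C(C)[C@H](O[Si](C)(C)C(C)(C)C)CC[C@@]1(C)/C=C/[C@H](OC(=O)C=C(C)C)[C@@]2(C)O[C@@H]2CC/C(CO[Si](C)(C)C(C)(C)C)=C\C1 | intermediate
21 | [(1S,2S,3E,5R,7E,11R)-5-[(3R)-3-hydroxy-4-methylpent-4-en-1-yl]-8-(hydroxymethyl)-1,5-dimethyl-12-oxabicyclo[9.1.0]dodeca-3,7-dien-2-yl] 3-methylbut-2-enoate | C=C(C)[C@H](O)CC[C@@]1(C)/C=C/[C@H](OC(=O)C=C(C)C)[C@@]2(C)O[C@@H]2CC/C(CO)=C\C1 | target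

**Step count**
Total: 12 steps. Longest linear sequence: 11 steps (4 → 6 → 8 → 9 → 10 → 11 → 12 → 14 → 15 → 16 → 20 → 21); 9 steps from geranial.

**Three steps most likely to fail**

Step 1 (the proposed new conjugate alkynylation). The hindered iminium ion may react too slowly with the weak π-nucleophile, or 1,2-addition may compete. The fallback uses known chemistry, sets out from 1 and comes back at 3. The known secondary-amine-catalysed Michael addition of nitromethane to β,β-disubstituted enals ((S)-α,α-diphenylprolinol trimethylsilyl ether, MeNO2, MeOH) gives (3R)-3,7-dimethyl-3-(nitromethyl)oct-6-enal F1. NaBH4 then gives (3R)-3,7-dimethyl-3-(nitromethyl)oct-6-en-1-ol F2. A Nef reaction (NaOMe, then aqueous TiCl3/NH4OAc) gives (3R)-3-methyl-3-(4-methylpent-3-en-1-yl)oxolan-2-ol F3. Ohira–Bestmann homologation (dimethyl (1-diazo-2-oxopropyl)phosphonate, K2CO3, MeOH) gives (3R)-3-ethynyl-3,7-dimethyloct-6-en-1-ol F4, and Dess–Martin oxidation gives 3.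

Step 11 (macrocyclisation). Cy2BH may reduce the epoxy aldehyde, the 11-membered ring may close slowly against oligomerisation, and the C2 selectivity is untested at this ring size. The fallback sets out from 16 and comes back at 20. Hydrostannation (Bu3SnH, PdCl2(PPh3)2 cat., THF) gives the vinylstannane (2S,3R)-3-[(3E,6R,9R)-9-[(tert-butyldimethylsilyl)oxy]-3-{[(tert-butyldimethylsilyl)oxy]methyl}-6,10-dimethyl-6-[(E)-2-(tributylstannyl)ethenyl]undeca-3,10-dien-1-yl]-2-methyloxirane-2-carbaldehyde F7. I2 in CH2Cl2 gives the vinyl iodide (2S,3R)-3-[(3E,6R,9R)-9-[(tert-butyldimethylsilyl)oxy]-3-{[(tert-butyldimethylsilyl)oxy]methyl}-6-[(E)-2-iodoethenyl]-6,10-dimethylundeca-3,10-dien-1-yl]-2-methyloxirane-2-carbaldehyde F8. Nozaki–Hiyama–Kishi ring closure (CrCl2, NiCl2 cat., DMSO/THF, high dilution) gives the macrocyclic alcohol (1R,2S,3E,5R,7E,11R)-5-{(3R)-3-[(tert-butyldimethylsilyl)oxy]-4-methylpent-4-en-1-yl}-8-{[(tert-butyldimethylsilyl)oxy]methyl}-1,5-dimethyl-12-oxabicyclo[9.1.0]dodeca-3,7-dien-2-ol F9, which is acylated with 17 (pyridine, DMAP) to give 20. If substrate control instead favours the epimer (1R,2R,3E,5R,7E,11R)-5-{(3R)-3-[(tert-butyldimethylsilyl)oxy]-4-methylpent-4-en-1-yl}-8-{[(tert-butyldimethylsilyl)oxy]methyl}-1,5-dimethyl-12-oxabicyclo[9.1.0]dodeca-3,7-dien-2-ol F10, Mitsunobu esterification with 3-methylbut-2-enoic acid (PPh3, diisopropyl azodicarboxylate) gives 20 with inversion.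

Step 10 (organocatalytic epoxidation). The sense and level of induction on this long-chain α-branched enal are not secured. The fallback sets out from 15 and comes back at 16. Luche reduction (NaBH4, CeCl3·7H2O, MeOH) gives (2E,6E,9R,12R)-12-[(tert-butyldimethylsilyl)oxy]-6-{[(tert-butyldimethylsilyl)oxy]methyl}-9-ethynyl-2,9,13-trimethyltetradeca-2,6,13-trien-1-ol F5. Katsuki–Sharpless epoxidation (Ti(OiPr)4, D-(−)-diethyl tartrate, t-BuOOH, 4 Å sieves, CH2Cl2, −20 °C) gives [(2R,3R)-3-[(3E,6R,9R)-9-[(tert-butyldimethylsilyl)oxy]-3-{[(tert-butyldimethylsilyl)oxy]methyl}-6-ethynyl-6,10-dimethylundeca-3,10-dien-1-yl]-2-methyloxiran-2-yl]methanol F6, and Dess–Martin oxidation gives 16.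

**Further compounds**
F1 | step 1 | (3R)-3,7-dimethyl-3-(nitromethyl)oct-6-enal | CC(C)=CCC[C@@](CC=O)(C)C[N+](=O)[O-]
F2 | step 1 | (3R)-3,7-dimethyl-3-(nitromethyl)oct-6-en-1-ol | CC(C)=CCC[C@@](CCO)(C)C[N+](=O)[O-]
F3 | step 1 | (3R)-3-methyl-3-(4-methylpent-3-en-1-yl)oxolan-2-ol | CC(C)=CCC[C@]1(C)CCOC1O
F4 | step 1 | (3R)-3-ethynyl-3,7-dimethyloct-6-en-1-ol | CC(C)=CCC[C@@](CCO)(C)C#C
F5 | step 10 | (2E,6E,9R,12R)-12-[(tert-butyldimethylsilyl)oxy]-6-{[(tert-butyldimethylsilyl)oxy]methyl}-9-ethynyl-2,9,13-trimethyltetradeca-2,6,13-trien-1-ol | C=C(C)[C@H](O[Si](C)(C)C(C)(C)C)CC[C@@](C/C=C(\CC/C=C(\C)CO)CO[Si](C)(C)C(C)(C)C)(C)C#C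
F6 | step 10 | [(2R,3R)-3-[(3E,6R,9R)-9-[(tert-butyldimethylsilyl)oxy]-3-{[(tert-butyldimethylsilyl)oxy]methyl}-6-ethynyl-6,10-dimethylundeca-3,10-dien-1-yl]-2-methyloxiran-2-yl]methanol | C=C(C)[C@H](O[Si](C)(C)C(C)(C)C)CC[C@@](C/C=C(\CC[C@H]1O[C@]1(C)CO)CO[Si](C)(C)C(C)(C)C)(C)C#C
F7 | step 11 | (2S,3R)-3-[(3E,6R,9R)-9-[(tert-butyldimethylsilyl)oxy]-3-{[(tert-butyldimethylsilyl)oxy]methyl}-6,10-dimethyl-6-[(E)-2-(tributylstannyl)ethenyl]undeca-3,10-dien-1-yl]-2-methyloxirane-2-carbaldehyde | C=C(C)[C@H](O[Si](C)(C)C(C)(C)C)CC[C@@](C/C=C(\CC[C@H]1O[C@]1(C)C=O)CO[Si](C)(C)C(C)(C)C)(C)/C=C/[Sn](CCCC)(CCCC)CCCC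
F8 | step 11 | (2S,3R)-3-[(3E,6R,9R)-9-[(tert-butyldimethylsilyl)oxy]-3-{[(tert-butyldimethylsilyl)oxy]methyl}-6-[(E)-2-iodoethenyl]-6,10-dimethylundeca-3,10-dien-1-yl]-2-methyloxirane-2-carbaldehyde | C=C(C)[C@H](O[Si](C)(C)C(C)(C)C)CC[C@@](C/C=C(\CC[C@H]1O[C@]1(C)C=O)CO[Si](C)(C)C(C)(C)C)(C)/C=C/I
F9 | step 11 | (1R,2S,3E,5R,7E,11R)-5-{(3R)-3-[(tert-butyldimethylsilyl)oxy]-4-methylpent-4-en-1-yl}-8-{[(tert-butyldimethylsilyl)oxy]methyl}-1,5-dimethyl-12-oxabicyclo[9.1.0]dodeca-3,7-dien-2-ol | C=C(C)[C@H](O[Si](C)(C)C(C)(C)C)CC[C@@]1(C)/C=C/[C@H](O)[C@@]2(C)O[C@@H]2CC/C(CO[Si](C)(C)C(C)(C)C)=C\C1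
F10 | step 11 | (1R,2R,3E,5R,7E,11R)-5-{(3R)-3-[(tert-butyldimethylsilyl)oxy]-4-methylpent-4-en-1-yl}-8-{[(tert-butyldimethylsilyl)oxy]methyl}-1,5-dimethyl-12-oxabicyclo[9.1.0]dodeca-3,7-dien-2-ol | C=C(C)[C@H](O[Si](C)(C)C(C)(C)C)CC[C@@]1(C)/C=C/[C@@H](O)[C@@]2(C)O[C@@H]2CC/C(CO[Si](C)(C)C(C)(C)C)=C\C1
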